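The route rests on cutting the pyran ring of the 2H-chromene at the aryl C8a–O1 bond and at the C3=C4 double bond. This uncovers 8-hydroxylinalool: O1, quaternary C2 (with its methyl and side chain) and C3 are the carbinol oxygen, carbinol carbon and vinyl CH of (S)-linalool, so the stereocentre is bought. In one flask the potassium alkoxide of silyl-protected (S)-8-hydroxylinalool displaces fluoride from 4-fluoro-3-vinylbenzaldehyde (the formyl group para to fluorine, at C6, activates and later becomes the bibenzyl link), and the resulting diene ether, not isolated, is closed by ruthenium-catalysed ring-closing metathesis. Methylenation and hydroboration/Suzuki coupling then attach the catechol ring.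

Key step: step 4

Assumption: (S)-(+)-linalool is purchased in high enantiomeric purity; it supplies C2 of the target and no bond to that carbon is broken anywhere in the route.

Step 1
Reactants: 1 (S)-(+)-linalool
Product: 2 (2E,6S)-2,6-dimethylocta-2,7-diene-1,6-diol
Conditions: SeO2 (0.3 equiv), t-BuOOH (3 equiv), salicylic acid (0.1 equiv), CH2Cl2, rt; then NaBH4 (0.3 equiv), MeOH, 0 °C
Reagents that add atoms: tert-butyl hydroperoxide, CC(C)(C)OO (oxygen atom, delivered through SeO2, O=[Se]=O)
Why: Riley-type allylic oxidation (ene reaction, then [2,3]-sigmatropic shift of the allylseleninic acid) should hydroxylate selectively the (E)-methyl group of the trisubstituted olefin, the borohydride polish returning any over-oxidised enal to the alcohol, while the vinyl group (no allylic hydrogen) and the carbinol stereocentre are not involved.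

Step 2
Reactants: 2 (2E,6S)-2,6-dimethylocta-2,7-diene-1,6-diol
Product: 3 (3S,6E)-8-[(tert-butyldimethylsilyl)oxy]-3,7-dimethylocta-1,6-dien-3-ol
Conditions: TBSCl (1.05 equiv), imidazole, CH2Cl2, 0 °C
Reagents that add atoms: tert-butyldimethylsilyl chloride, CC(C)(C)[Si](C)(C)Cl
Why: Selective O-silylation, far faster at the unhindered primary allylic hydroxyl than at the tertiary carbinol, which must stay free as the nucleophile of step 4.

Step 3
Reactants: 4 3-bromo-4-fluorobenzaldehyde
Product: 5 3-ethenyl-4-fluorobenzaldehyde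
Conditions: vinylboronic acid pinacol ester, PdCl2(dppf) (3 mol %), K2CO3, dioxane/H2O, 80 °C
Reagents that add atoms: 4,4,5,5-tetramethyl-2-vinyl-1,3,2-dioxaborolane, C=CB1OC(C)(C)C(C)(C)O1
Why: Suzuki–Miyaura coupling in which oxidative addition occurs at C–Br only, the C–F bond and the formyl group being inert under the mild carbonate conditions.

Step 4
Reactants: 3 (3S,6E)-8-[(tert-butyldimethylsilyl)oxy]-3,7-dimethylocta-1,6-dien-3-ol; 5 3-ethenyl-4-fluorobenzaldehyde
Product: 7 (2S)-2-{(3E)-5-[(tert-butyldimethylsilyl)oxy]-4-methylpent-3-en-1-yl}-2-methyl-2H-chromene-6-carbaldehyde, via styrenyl linalyl ether 6 (not isolated)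
Conditions: KH (1.0 equiv), THF, 0 °C; then 5 (1.1 equiv), 18-crown-6 (0.2 equiv), 0 °C to rt; then toluene (0.02 M), second-generation Grubbs catalyst (H2IMes)(PCy3)Cl2Ru=CHPh (5 mol %), 50 °C
Reagents that add atoms: none
Why: The potassium alkoxide of 3 adds to the fluorine-bearing carbon of 5, the anionic adduct being stabilised by the para-formyl group, and loss of fluoride forms the aryl C8a–O1 bond (SNAr); the ruthenium alkylidene then loads onto the styrene vinyl group of ether 6 and closes onto the linalyl vinyl group through a ruthenacyclobutane, releasing ethene and forming C3=C4. The closest known reactions are the etherification of para-acyl fluoroarenes with tertiary alkoxides and the ring-closing metathesis of 2-vinylphenyl allyl ethers to 2H-chromenes. The pyran ring is closed by ring-closing olefin metathesis to a six-membered ring, whose size enforces the cis olefin. No stereocentre is created: C2 is the carbinol carbon of (S)-linalool, none of its four bonds is broken, and the conditions (50 °C at most, no acid) stay below the ionisation and Claisen thresholds of the tertiary allyl aryl ether 6. The step needs O-arylation in preference to addition at the formyl group, which the reversibility of hemiacetal formation against irreversible fluoride loss should secure, and metathesis between the two monosubstituted olefins in preference to cyclopentene formation with the trisubstituted olefin, which their much higher reactivity should secure.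

Step 5
Reactants: 7 (2S)-2-{(3E)-5-[(tert-butyldimethylsilyl)oxy]-4-methylpent-3-en-1-yl}-2-methyl-2H-chromene-6-carbaldehyde
Product: 8 (2S)-6-ethenyl-2-{(3E)-5-[(tert-butyldimethylsilyl)oxy]-4-methylpent-3-en-1-yl}-2-methyl-2H-chromene
Conditions: Ph3PCH3Br, KOtBu, THF, 0 °C to rt
Reagents that add atoms: methyltriphenylphosphonium bromide, C[P+](c1ccccc1)(c1ccccc1)c1ccccc1.[Br-]
Why: Wittig methylenation of the non-enolisable aryl aldehyde, with the silyl ether and both olefins inert to the ylide.

Step 6
Reactants: 9 3-bromobenzene-1,2-diol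
Product: 10 1-bromo-2,3-bis(methoxymethoxy)benzene
Conditions: MOMCl (2.5 equiv), i-Pr2NEt, CH2Cl2, 0 °C to rt
Reagents that add atoms: chloromethyl methyl ether, COCCl
Why: Williamson-type O-alkylation of both phenols gives a base-stable catechol protection that survives the aqueous phosphate of step 7 and leaves in acid at the end.

Step 7
Reactants: 8 (2S)-6-ethenyl-2-{(3E)-5-[(tert-butyldimethylsilyl)oxy]-4-methylpent-3-en-1-yl}-2-methyl-2H-chromene; 10 1-bromo-2,3-bis(methoxymethoxy)benzene
Product: 12 (2S)-6-{2-[2,3-bis(methoxymethoxy)phenyl]ethyl}-2-{(3E)-5-[(tert-butyldimethylsilyl)oxy]-4-methylpent-3-en-1-yl}-2-methyl-2H-chromene, via B-alkyl-9-BBN adduct 11 (not isolated)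
Conditions: 9-BBN (1.1 equiv), THF, 0 °C to rt; then K3PO4 (3 M aq.), 10, Pd(OAc)2 (5 mol %), SPhos (10 mol %), THF, 60 °C
Reagents that add atoms: none
Why: Anti-Markovnikov hydroboration with the bulky 9-BBN should select the terminal aryl vinyl group over the hindered cis-olefin of the chromene and the trisubstituted olefin, and the B-alkyl Suzuki–Miyaura coupling then forms the sp3–sp2 bond of the bibenzyl without touching the stereocentre.

Step 8
Reactants: 12 (2S)-6-{2-[2,3-bis(methoxymethoxy)phenyl]ethyl}-2-{(3E)-5-[(tert-butyldimethylsilyl)oxy]-4-methylpent-3-en-1-yl}-2-methyl-2H-chromene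
Product: 13 3-{2-[(2S)-2-[(3E)-5-hydroxy-4-methylpent-3-en-1-yl]-2-methyl-2H-chromen-6-yl]ethyl}benzene-1,2-diol
Conditions: HCl (1 M in MeOH), rt to 40 °C, argon
Reagents that add atoms: none
Why: Acid-catalysed acetal methanolysis of both aryl methoxymethyl ethers and methanolysis of the primary silyl ether should unveil the three hydroxyls in one operation, the 2,2-dialkylchromene ether and the quaternary stereocentre being stable to dilute methanolic acid.

Compound list
1 | (S)-(+)-linalool, (3S)-3,7-dimethylocta-1,6-dien-3-ol | CC(C)=CCC[C@@](C)(C=C)O | starting material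
2 | (2E,6S)-2,6-dimethylocta-2,7-diene-1,6-diol | C/C(=C\CC[C@@](C)(C=C)O)CO | intermediate
3 | (3S,6E)-8-[(tert-butyldimethylsilyl)oxy]-3,7-dimethylocta-1,6-dien-3-ol | C/C(=C\CC[C@@](C)(C=C)O)CO[Si](C)(C)C(C)(C)C | intermediate
4 | 3-bromo-4-fluorobenzaldehyde | O=Cc1ccc(F)c(Br)c1 | starting material
5 | 3-ethenyl-4-fluorobenzaldehyde | O=Cc1ccc(F)c(C=C)c1 | intermediate
6 | 4-{[(3S,6E)-8-[(tert-butyldimethylsilyl)oxy]-3,7-dimethylocta-1,6-dien-3-yl]oxy}-3-ethenylbenzaldehyde (not isolated) | C/C(=C\CC[C@@](C)(C=C)Oc1ccc(C=O)cc1C=C)CO[Si](C)(C)C(C)(C)C | intermediate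
7 | (2S)-2-{(3E)-5-[(tert-butyldimethylsilyl)oxy]-4-methylpent-3-en-1-yl}-2-methyl-2H-chromene-6-carbaldehyde | C/C(=C\CC[C@@]1(C)C=Cc2cc(C=O)ccc2O1)CO[Si](C)(C)C(C)(C)C | intermediate
8 | (2S)-6-ethenyl-2-{(3E)-5-[(tert-butyldimethylsilyl)oxy]-4-methylpent-3-en-1-yl}-2-methyl-2H-chromene | C/C(=C\CC[C@@]1(C)C=Cc2cc(C=C)ccc2O1)CO[Si](C)(C)C(C)(C)C | intermediate
9 | 3-bromobenzene-1,2-diol | Oc1cccc(Br)c1O | starting material
10 | 1-bromo-2,3-bis(methoxymethoxy)benzene | COCOc1cccc(Br)c1OCOC | intermediate
11 | 9-{2-[(2S)-2-{(3E)-5-[(tert-butyldimethylsilyl)oxy]-4-methylpent-3-en-1-yl}-2-methyl-2H-chromen-6-yl]ethyl}-9-borabicyclo[3.3.1]nonane (not isolated) | C/C(=C\CC[C@@]1(C)C=Cc2cc(CCB3C4CCCC3CCC4)ccc2O1)CO[Si](C)(C)C(C)(C)C | intermediate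
12 | (2S)-6-{2-[2,3-bis(methoxymethoxy)phenyl]ethyl}-2-{(3E)-5-[(tert-butyldimethylsilyl)oxy]-4-methylpent-3-en-1-yl}-2-methyl-2H-chromene | C/C(=C\CC[C@@]1(C)C=Cc2cc(CCc3cccc(OCOC)c3OCOC)ccc2O1)CO[Si](C)(C)C(C)(C)C | intermediate
13 | 3-{2-[(2S)-2-[(3E)-5-hydroxy-4-methylpent-3-en-1-yl]-2-methyl-2H-chromen-6-yl]ethyl}benzene-1,2-diol (CNP0267525.1) | C/C(=C\CC[C@@]1(C)C=Cc2cc(CCc3cccc(O)c3O)ccc2O1)CO | target

Total step count: 8. Longest linear sequence: 6 steps (steps 1, 2, 4, 5, 7, 8).

Steps most likely to fail

Step 4. The hindered tertiary alkoxide may add to the formyl group and enter hydride-transfer (Cannizzaro/Tishchenko-type) pathways faster than it displaces the fluoride flanked by the vinyl group. In the second stage, residual base may degrade the ruthenium catalyst, or the alkylidene may close onto the trisubstituted olefin. The fallback sets out from 3 and changes the activating group and the staging. The alkoxide of 3 (NaH, DMF, 0 °C to rt) is arylated with 4-fluoro-3-ethenylbenzonitrile F1, made from commercial 3-bromo-4-fluorobenzonitrile under the coupling conditions of step 3; its nitrile activates the fluoride but offers no carbonyl to the alkoxide. The ether 4-{[(3S,6E)-8-[(tert-butyldimethylsilyl)oxy]-3,7-dimethylocta-1,6-dien-3-yl]oxy}-3-ethenylbenzonitrile F2 is isolated and purified free of base. It is then closed in a separate flask (second-generation Grubbs catalyst, toluene, 50 °C) to (2S)-2-{(3E)-5-[(tert-butyldimethylsilyl)oxy]-4-methylpent-3-en-1-yl}-2-methyl-2H-chromene-6-carbonitrile F3. Reduction with i-Bu2AlH (toluene, −78 °C, aqueous tartrate work-up) gives the aldehyde, and the route is rejoined at 7.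

Step 8. Protic acid may ionise the primary allylic alcohol (methyl ether formation or allylic transposition) or open the tertiary allylic aryl ether of the chromene, and the freed catechol may be oxidised by air during a long reaction. The fallback sets out from 12 and replaces the single protic step by two orthogonal, non-protic ones. TMSOTf with 2,2'-bipyridyl (CH2Cl2, 0 °C, then water) removes only the two aryl methoxymethyl groups and gives the silyl ether 3-{2-[(2S)-2-{(3E)-5-[(tert-butyldimethylsilyl)oxy]-4-methylpent-3-en-1-yl}-2-methyl-2H-chromen-6-yl]ethyl}benzene-1,2-diol F4. Bu4NF buffered with AcOH (THF, 0 °C, argon) then cleaves the silyl ether and the route comes back at 13.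

Step 1. The acidic selenium medium may isomerise or cyclise the unprotected tertiary allylic alcohol, and over-oxidation with incomplete conversion may leave a mixture that is hard to separate. The fallback sets out from 1 and builds the (E)-allylic alcohol by cleavage and olefination instead of C–H oxidation. Ozonolysis with one equivalent of O3 (CH2Cl2/MeOH, −78 °C, then Me2S) cleaves the electron-rich trisubstituted olefin first and gives the hydroxy-aldehyde as its lactol (5S)-5-ethenyl-5-methyloxolan-2-ol F5. Wittig reaction with the stabilised ylide Ph3P=C(CH3)CO2Et (toluene, 80 °C) should give ethyl (2E,6S)-6-hydroxy-2,6-dimethylocta-2,7-dienoate F6 with E selectivity. Reduction with i-Bu2AlH (CH2Cl2, −78 °C) returns to the route at 2.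

Further compounds
F1 | step 4 | 4-fluoro-3-ethenylbenzonitrile | N#Cc1ccc(F)c(C=C)c1
F2 | step 4 | 4-{[(3S,6E)-8-[(tert-butyldimethylsilyl)oxy]-3,7-dimethylocta-1,6-dien-3-yl]oxy}-3-ethenylbenzonitrile | C/C(=C\CC[C@@](C)(C=C)Oc1ccc(C#N)cc1C=C)CO[Si](C)(C)C(C)(C)C
F3 | step 4 | (2S)-2-{(3E)-5-[(tert-butyldimethylsilyl)oxy]-4-methylpent-3-en-1-yl}-2-methyl-2H-chromene-6-carbonitrile | C/C(=C\CC[C@@]1(C)C=Cc2cc(C#N)ccc2O1)CO[Si](C)(C)C(C)(C)C
F4 | step 8 | 3-{2-[(2S)-2-{(3E)-5-[(tert-butyldimethylsilyl)oxy]-4-methylpent-3-en-1-yl}-2-methyl-2H-chromen-6-yl]ethyl}benzene-1,2-diol | C/C(=C\CC[C@@]1(C)C=Cc2cc(CCc3cccc(O)c3O)ccc2O1)CO[Si](C)(C)C(C)(C)C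
F5 | step 1 | (5S)-5-ethenyl-5-methyloxolan-2-ol | OC1CC[C@@](C)(C=C)O1
F6 | step 1 | ethyl (2E,6S)-6-hydroxy-2,6-dimethylocta-2,7-dienoate | CCOC(=O)/C(C)=C/CC[C@@](C)(C=C)O
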